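In a closed, stirred vessel of constant volume, electrophile meets a fixed charge of nucleophile while gas feeds free base into the solution.

    electrophile + nucleophile ⇌ acid set free + product (K1 = 0.73, k1 = 260 M⁻¹ s⁻¹)
    nucleophile + acid set free ⇌ protonated nucleophile, settled at all times (K2 = 7.0 × 10⁶ M⁻¹)
    acid set free + free base ⇌ salt of the base (K3 = 3.5 × 10⁵ M⁻¹, k3 = 3100 M⁻¹ s⁻¹)
    gas ⇌ free base, rate k4*(csat - [free base]) (k4 = 67 s⁻¹, csat = 0.12 mM)
    2 electrophile → homo dimer (k5 = 0.22 M⁻¹ s⁻¹)

| flask | electrophile | nucleophile | gas | time |
|---|---|---|---|---|
| teal | 5.0 × 10⁻⁴ M | 0.950 mM | 0.12 mM (held) | 4.0 s |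
| ochre | 0.0010 M | 0.950 mM | 0.12 mM (held) | 4.0 s |
| red | 0.0020 M | 0.950 mM | 0.12 mM (held) | 4.0 s |
| amber | 0.0040 M | 0.950 mM | 0.12 mM (held) | 4.0 s |
| violet | 0.0080 M | 0.950 mM | 0.12 mM (held) | 4.0 s |

- in percentages every species weighs as the electrophile in it: one homo dimer counts as two
- two of one species on the left: rate k times its square, two consumed each time
- at the start none of free base is dissolved
- "hardly changes" means that all values lie within two and a half points (for a concentration: within two and a half percent of the largest)
- run time (teal): 4.0 s

* [product] at the end for teal, ochre, red, amber, violet, in this order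
* the course of these numbers from the first flask to the last (falls all the way / falls, then rises / hardly changes / rises all the way / rises, then falls)

We start with the acid that each turn of the first step sets free. At balance, nucleophile holds it with a weight of 6600 (the binding constant times c(nucleophile) at the start), against 42.0 for free base at saturation, so in our reckoning each acid takes one more nucleophile. A turn therefore costs two nucleophile, and in our reckoning product has a ceiling of 4.75 × 10⁻⁴ M, half the nucleophile charge. Every electrophile charge exceeds this, so nucleophile is the limiting reagent.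

Now we freeze electrophile at its charge. Nucleophile then falls in a pseudo-first-order way, and the run folds into one depletion number: the run time divided by the mean life of nucleophile, which is 1.04 for teal. It counts how many mean lives fit into the run, and product reaches the ceiling times one minus e to the minus that number. With 16.6 for violet and 8.32 for amber, our row is 3.07 × 10⁻⁴ M, 4.16 × 10⁻⁴ M, 4.68 × 10⁻⁴ M, 4.75 × 10⁻⁴ M and 4.75 × 10⁻⁴ M.

Is one number enough? The freeze must hold. Violet's reckoned product uses 5.94% of its electrophile, but teal's uses 61.4%. So in teal electrophile falls during the run, and we expect the flask to stand below our teal value. We commit to a course that rises and flattens at the ceiling.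

The forecast gives 2.450 × 10⁻⁴ M, 3.750 × 10⁻⁴ M, 4.590 × 10⁻⁴ M, 4.780 × 10⁻⁴ M and 4.880 × 10⁻⁴ M, rises all the way, on the ground that “more electrophile simply approaches that cap faster”; its teal value lies below ours.

The flask gives 2.45 × 10⁻⁴ M, 3.75 × 10⁻⁴ M, 4.60 × 10⁻⁴ M, 4.81 × 10⁻⁴ M and 4.91 × 10⁻⁴ M, and the course rises all the way. In teal, with a depletion number of 1.04, the half-life of electrophile by the forward rate of the first step is 3.8 s at 1.33 s, shorter than the run of 4.0 s; electrophile ends at 50.9% of its charge, and product lies below our 3.07 × 10⁻⁴ M. In amber the number 8.32 gives 4.75 × 10⁻⁴ M, and the flask stands above that at 4.81 × 10⁻⁴ M, with 0.62% of its nucleophile unbound at 4.00 s.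

All constants were set for the occasion; no experiment stands behind them.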